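**Retrosynthetic overview**

1. The target comes from α-face epoxidation and C-4 acylation of a cis-fused hydroazulene-3,4-diol, itself made by convex-face reduction of the 4-ketone.
2. The seven-membered ring is formed last: photochemical 1,3-acyl shift of a 2-isopropenyl cis-bicyclo[3.3.0]octan-1-one makes the C4–C5 bond and expands the cyclopentanone by two carbons.
3. That cyclopentanone (second ring) comes from a new photocatalytic dehydrogenative acyl-radical cyclisation of a cis prenyl/formyl cyclopentane, which also locks the cis ring fusion.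
4. The quaternary C-8a comes from an anionic oxy-Cope rearrangement of the prenyl Grignard adduct of a cyclopentenecarbaldehyde, steered by the adjacent carbinol centre.
5. The first five-membered ring and the C-3 carbinol stereocentre come from ozonolysis/aldol ring contraction of (S)-(+)-terpinen-4-ol.

Assumption: (S)-(+)-terpinen-4-ol is bought at ≥98% ee, and azulene numbering is used for the bicyclic compounds (C-3 carbinol, C-3a/C-8a ring fusion, C-4 ester carbon, C-6/C-7 alkene or epoxide).

**Route**

Step 1
Reactants: 1 (S)-(+)-terpinen-4-ol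
Product: 2 triethyl{[(1S)-4-methyl-1-(propan-2-yl)cyclohex-3-en-1-yl]oxy}silane
Conditions: Et3SiOTf, 2,6-lutidine, CH2Cl2, 0 °C
Reagents that add atoms: triethylsilyl trifluoromethanesulfonate, CC[Si](CC)(CC)OS(=O)(=O)C(F)(F)F
Why: Silyl ether formation with the silyl triflate caps the hindered tertiary alcohol so that in step 2 only the newly formed hydroxyl can be eliminated, and the purchased stereocentre is untouched.

Step 2
Reactants: 2 triethyl{[(1S)-4-methyl-1-(propan-2-yl)cyclohex-3-en-1-yl]oxy}silane
Product: 4 (5R)-2-methyl-5-(propan-2-yl)-5-[(triethylsilyl)oxy]cyclopent-1-ene-1-carbaldehyde, via keto aldehyde 3 (not isolated)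
Conditions: O3, CH2Cl2, −78 °C; Me2S, −78 °C → rt; then piperidine (0.2 equiv), AcOH (0.2 equiv), toluene, 50 °C
Reagents that add atoms: ozone, [O-][O+]=O
Why: Ozonolysis of the ring alkene followed by an enamine-mediated intramolecular aldol condensation of the aldehyde α-carbon onto the methyl ketone (the ring contraction established for limonene-type keto aldehydes) gives the cyclopentenecarbaldehyde, with dehydration toward the free tertiary hydroxyl and not the silyl ether, and the quaternary stereocentre is not involved.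

Step 3
Reactants: 4 (5R)-2-methyl-5-(propan-2-yl)-5-[(triethylsilyl)oxy]cyclopent-1-ene-1-carbaldehyde; 5 prenylmagnesium chloride
Product: 7 (1R)-2-(1-hydroxy-2,2-dimethylbut-3-en-1-yl)-3-methyl-1-(propan-2-yl)cyclopent-2-en-1-ol (carbinol epimers), via silyl-protected carbinol 6 (not isolated)
Conditions: 5 (1.5 equiv), THF, −78 °C; then nBu4NF (3 equiv), THF, 40 °C
Reagents that add atoms: prenylmagnesium chloride, CC(C)=CC[Mg]Cl
Why: Allylic Grignard 1,2-addition through the six-membered SE2′ transition state gives the reverse-prenyl carbinol and fluoride desilylation frees the tertiary alcohol, the new carbinol centre being an inconsequential epimer mixture because it becomes sp2 in step 4.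

Step 4
Reactants: 7 (1R)-2-(1-hydroxy-2,2-dimethylbut-3-en-1-yl)-3-methyl-1-(propan-2-yl)cyclopent-2-en-1-ol
Product: 9 (1R,2S,5R)-5-hydroxy-2-methyl-2-(3-methylbut-2-en-1-yl)-5-(propan-2-yl)cyclopentane-1-carbaldehyde, via dipotassium enolate 8 (not isolated)
Conditions: KH (2.5 equiv), 18-crown-6 (2.5 equiv), THF, 0 → 40 °C; AcOH, −78 °C → rt
Reagents that add atoms: none
Why: The anionic oxy-Cope rearrangement of the potassium 1,5-dien-3-olate forms the quaternary C–C bond on the cyclopentene face syn to the small alkoxide and anti to the isopropyl group of the purchased carbinol centre (the dianion cannot undergo β-elimination or retro-aldol cleavage), and buffered protonation/equilibration of the enolate places the formyl group cis to the hydroxyl (hydrogen-bonded, trans to isopropyl) and therefore cis to the prenyl group.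

Step 5
Reactants: 9 (1R,2S,5R)-5-hydroxy-2-methyl-2-(3-methylbut-2-en-1-yl)-5-(propan-2-yl)cyclopentane-1-carbaldehyde
Product: 10 (2R,3aS,6R,6aR)-6-hydroxy-3a-methyl-2-(prop-1-en-2-yl)-6-(propan-2-yl)hexahydropentalen-1(2H)-one (cis-fused; C-2 epimer also usable)
Conditions: (nBu4N)4W10O32 (2 mol%), CoCl(dmgH)2(py) (5 mol%), MeCN, 390 nm LEDs, Ar, 25 °C
Reagents that add atoms: none
Why: Proposed new method: a decatungstate/cobaloxime dual-catalytic acceptorless dehydrogenative acyl-radical cyclisation (a formal acyl-ene reaction) in which excited decatungstate abstracts the hydridic formyl hydrogen, the acyl radical closes 5-exo-trig onto the cis prenyl alkene (only the cis-fused bicyclo[3.3.0]octanone can form, so the ring-fusion hydrogen is fixed cis to the angular methyl, with the side chain on the convex face), and divalent cobalt removes a statistically favoured, polarity-matched methyl hydrogen from the tertiary radical to give the isopropenyl β,γ-unsaturated ketone with release of H2, the closest known reaction types being decatungstate-photocatalysed hydroacylation of alkenes and decatungstate/cobaloxime dehydrogenative Heck-type acylation of styrenes, neither shown for an intramolecular contra-thermodynamic desaturation on an unactivated trisubstituted alkene.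

Step 6
Reactants: 10 (2R,3aS,6R,6aR)-6-hydroxy-3a-methyl-2-(prop-1-en-2-yl)-6-(propan-2-yl)hexahydropentalen-1(2H)-one
Product: 11 (3R,3aR,8aS)-3-hydroxy-6,8a-dimethyl-3-(propan-2-yl)-2,3,3a,5,8,8a-hexahydroazulen-4(1H)-one (cis-fused)
Conditions: hν (300 nm, Pyrex), degassed cyclohexane (0.01 M), 20 °C, to about 70% conversion (10 recycled)
Reagents that add atoms: none
Why: The photochemical 1,3-acyl shift of a β,γ-unsaturated ketone (singlet n,π* α-cleavage of the allylic acyl bond and recombination of the acyl carbon at the methylene terminus of the allyl unit) forms the C4–C5 bond and expands the cyclopentanone to the cis-trisubstituted cyclohept-3-enone, as known for 2-alkenylcycloalkanones, with both C-2 epimers of 10 converging and the ring-fusion centres retained because they are not involved.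

Step 7
Reactants: 11 (3R,3aR,8aS)-3-hydroxy-6,8a-dimethyl-3-(propan-2-yl)-2,3,3a,5,8,8a-hexahydroazulen-4(1H)-one
Product: 12 (3R,3aS,4R,8aS)-6,8a-dimethyl-3-(propan-2-yl)-1,2,3,3a,4,5,8,8a-octahydroazulene-3,4-diol
Conditions: Li[HB(sec-Bu)3], THF, −78 °C; H2O
Reagents that add atoms: none
Why: In this substrate-controlled ketone reduction the bulky hydride attacks the convex α face of the cis-fused hydroazulenone, anti to the adjacent quaternary carbinol carbon, and gives the 4β-alcohol syn to the tertiary hydroxyl.

Step 8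
Reactants: 12 (3R,3aS,4R,8aS)-6,8a-dimethyl-3-(propan-2-yl)-1,2,3,3a,4,5,8,8a-octahydroazulene-3,4-diol; 13 4-acetoxybenzoyl chloride
Product: 15 (3R,3aS,4R,8aS)-3-hydroxy-6,8a-dimethyl-3-(propan-2-yl)-1,2,3,3a,4,5,8,8a-octahydroazulen-4-yl 4-hydroxybenzoate, via aryl acetate 14 (not isolated)
Conditions: 13 (1.5 equiv), Et3N, DMAP (0.2 equiv), CH2Cl2, 0 °C → rt; then pyrrolidine, 0 °C
Reagents that add atoms: 4-acetoxybenzoyl chloride, CC(=O)Oc1ccc(cc1)C(Cl)=O
Why: DMAP-catalysed acylation occurs only at the secondary alcohol (the tertiary one is inert) with retention at C-4, and aminolysis by pyrrolidine then cleaves the aryl acetate much faster than the hindered secondary benzoate.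

Step 9
Reactants: 15 (3R,3aS,4R,8aS)-3-hydroxy-6,8a-dimethyl-3-(propan-2-yl)-1,2,3,3a,4,5,8,8a-octahydroazulen-4-yl 4-hydroxybenzoate
Product: 16 (3R,3aS,4R,6R,7S,8aS)-6,7-epoxy-3-hydroxy-6,8a-dimethyl-3-(propan-2-yl)decahydroazulen-4-yl 4-hydroxybenzoate (CNP0163817.4)
Conditions: dimethyldioxirane, acetone, −20 → 0 °C
Reagents that add atoms: dimethyldioxirane, CC1(C)OO1
Why: Neutral dioxirane epoxidation of the only alkene takes place on the convex α face, anti to the homoallylic β-aroyloxy group and the concave five-membered ring, to give the α-epoxide without acid that could trigger transannular opening by the tertiary hydroxyl.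

**Compound list**

1 | (S)-(+)-terpinen-4-ol, (1S)-4-methyl-1-(propan-2-yl)cyclohex-3-en-1-ol | CC(C)[C@]1(O)CCC(C)=CC1 | starting material
2 | triethyl{[(1S)-4-methyl-1-(propan-2-yl)cyclohex-3-en-1-yl]oxy}silane | CC(C)[C@]1(O[Si](CC)(CC)CC)CCC(C)=CC1 | intermediate
3 | (3S)-6-oxo-3-(propan-2-yl)-3-[(triethylsilyl)oxy]heptanal | CC(C)[C@](CC=O)(O[Si](CC)(CC)CC)CCC(C)=O | intermediate (not isolated)
4 | (5R)-2-methyl-5-(propan-2-yl)-5-[(triethylsilyl)oxy]cyclopent-1-ene-1-carbaldehyde | CC(C)[C@]1(O[Si](CC)(CC)CC)CCC(C)=C1C=O | intermediate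
5 | prenylmagnesium chloride, (3-methylbut-2-en-1-yl)magnesium chloride | CC(C)=CC[Mg]Cl | starting material
6 | 2,2-dimethyl-1-{(5R)-2-methyl-5-(propan-2-yl)-5-[(triethylsilyl)oxy]cyclopent-1-en-1-yl}but-3-en-1-ol (carbinol epimers) | CC(C)[C@]1(O[Si](CC)(CC)CC)CCC(C)=C1C(O)C(C)(C)C=C | intermediate (not isolated)
7 | (1R)-2-(1-hydroxy-2,2-dimethylbut-3-en-1-yl)-3-methyl-1-(propan-2-yl)cyclopent-2-en-1-ol (carbinol epimers) | CC(C)[C@]1(O)CCC(C)=C1C(O)C(C)(C)C=C | intermediate
8 | dipotassium (1R,3S)-3-methyl-3-(3-methylbut-2-en-1-yl)-2-(oxidomethylidene)-1-(propan-2-yl)cyclopentan-1-olate | [K+].[K+].CC(C)[C@]1([O-])CC[C@@](C)(CC=C(C)C)C1=C[O-] | intermediate (not isolated)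
9 | (1R,2S,5R)-5-hydroxy-2-methyl-2-(3-methylbut-2-en-1-yl)-5-(propan-2-yl)cyclopentane-1-carbaldehyde | CC(C)[C@]1(O)CC[C@@](C)(CC=C(C)C)[C@H]1C=O | intermediate
10 | (2R,3aS,6R,6aR)-6-hydroxy-3a-methyl-2-(prop-1-en-2-yl)-6-(propan-2-yl)hexahydropentalen-1(2H)-one (major C-2 epimer) | CC(C)[C@]1(O)CC[C@@]2(C)C[C@H](C(C)=C)C(=O)[C@H]21 | intermediate
11 | (3R,3aR,8aS)-3-hydroxy-6,8a-dimethyl-3-(propan-2-yl)-2,3,3a,5,8,8a-hexahydroazulen-4(1H)-one | CC(C)[C@]1(O)CC[C@@]2(C)CC=C(C)CC(=O)[C@H]21 | intermediate
12 | (3R,3aS,4R,8aS)-6,8a-dimethyl-3-(propan-2-yl)-1,2,3,3a,4,5,8,8a-octahydroazulene-3,4-diol | CC(C)[C@]1(O)CC[C@@]2(C)CC=C(C)C[C@@H](O)[C@H]21 | intermediate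
13 | 4-acetoxybenzoyl chloride | CC(=O)Oc1ccc(cc1)C(Cl)=O | starting material
14 | (3R,3aS,4R,8aS)-3-hydroxy-6,8a-dimethyl-3-(propan-2-yl)-1,2,3,3a,4,5,8,8a-octahydroazulen-4-yl 4-acetoxybenzoate | CC(C)[C@]1(O)CC[C@@]2(C)CC=C(C)C[C@@H](OC(=O)c3ccc(OC(C)=O)cc3)[C@H]21 | intermediate (not isolated)
15 | (3R,3aS,4R,8aS)-3-hydroxy-6,8a-dimethyl-3-(propan-2-yl)-1,2,3,3a,4,5,8,8a-octahydroazulen-4-yl 4-hydroxybenzoate | CC(C)[C@]1(O)CC[C@@]2(C)CC=C(C)C[C@@H](OC(=O)c3ccc(O)cc3)[C@H]21 | intermediate
16 | (3R,3aS,4R,6R,7S,8aS)-6,7-epoxy-3-hydroxy-6,8a-dimethyl-3-(propan-2-yl)decahydroazulen-4-yl 4-hydroxybenzoate | CC(C)[C@]1(O)CC[C@@]2(C)C[C@@H]3O[C@]3(C)C[C@@H](OC(=O)c3ccc(O)cc3)[C@H]21 | target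

**Step count and risks**

Total steps: 9. Longest linear sequence: 9 steps (1 → 16); 5 and 13 are purchased.

Three steps most likely to fail:

- **Step 5 (the proposed new reaction).** It could fail through competing allylic C–H abstraction, plain hydroacylation to the saturated ketone, or desaturation toward the conjugated isopropylidene ketone. The fallback uses known chemistry, sets out from 9 and comes back at 10. Me2AlCl (2.2 equiv, CH2Cl2, −78 → −20 °C) promotes the intramolecular carbonyl-ene reaction of the aldehyde with the prenyl alkene to give the isopropenyl bicyclic diol F1. Dess–Martin periodinane then oxidises the secondary alcohol to 10.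

- **Step 6 (photochemical ring expansion).** It could stall at an unfavourable photostationary state or lose material to decarbonylation. The fallback sets out from 9 and comes back at 11, bypassing 10. 2-Methylallylmagnesium chloride adds to the aldehyde to give the diene diol F2. Ring-closing metathesis with the second-generation Hoveyda–Grubbs catalyst (toluene, 80 °C) closes the trisubstituted cycloheptene with loss of 2-methylpropene to give the cycloheptene diol F3. Dess–Martin periodinane then gives 11.

- **Step 4 (anionic oxy-Cope).** The rearrangement onto the tetrasubstituted alkene may be slow, the face selectivity may be modest, and the aldol-type product may cleave on quench.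

Further compounds
F1 | step 5 | (3aS,6R,6aS)-3a-methyl-2-(prop-1-en-2-yl)-6-(propan-2-yl)octahydropentalene-1,6-diol (cis-fused, epimers at C-1 and C-2) | CC(C)[C@]1(O)CC[C@@]2(C)CC(C(C)=C)C(O)[C@H]21
F2 | step 6 | (1R,2S,3S)-2-(1-hydroxy-3-methylbut-3-en-1-yl)-3-methyl-3-(3-methylbut-2-en-1-yl)-1-(propan-2-yl)cyclopentan-1-ol (carbinol epimers) | CC(C)[C@]1(O)CC[C@@](C)(CC=C(C)C)[C@H]1C(O)CC(C)=C
F3 | step 6 | (3R,3aS,8aS)-6,8a-dimethyl-3-(propan-2-yl)-1,2,3,3a,4,5,8,8a-octahydroazulene-3,4-diol (C-4 epimers) | CC(C)[C@]1(O)CC[C@@]2(C)CC=C(C)CC(O)[C@H]21
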